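**Plan**
- **Cuts:** after the two O-benzyl groups, ring A is opened at C4a–C5 and C8–C8a. Ring C then loses the sulfur at C4a and the acetate at C3–O, and is opened at C2–C3 and O1–C8a. This leads back to 3,4-bis(benzyloxy)benzaldehyde, which supplies ring B, C2 and O1.
- **Enabling feature:** ring A carries its oxygens at C5 (OH) and C7 (OMe), meta to each other, with only hydrogens at C6 and C8. C5–C6–C7–C8 is therefore the chain of a 1,3-dioxygenated butadiene whose two oxygens are already differentiated (silyl versus methyl), and C4a=C8a is the enone alkene of a ring C dihydropyranone.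
- **Forward order:** ring B is bought and ring C is made first by an asymmetric hetero-Diels–Alder reaction. C3 is then acetoxylated, and pyranone C5 (future C4a) is sulfenylated and oxidised. Ring A is grown last by [4+2] cycloaddition with loss of sulfenic acid and methanol, and hydrogenolysis ends the route.
- **Stereochemistry:** C2 comes from the (S)-BINOL–Ti(OiPr)4 catalyst and C3 from substrate control, since the acetate enters trans to the C2 aryl group. The annulation leaves no new stereocentre and stays neutral, which spares both centres.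

Key step: step 6

Assumption: with (S)-BINOL–Ti(OiPr)4 the diene is taken to attack the Si face of aldehyde 1, the sense known for benzaldehyde; if 1 responded in the opposite sense, (R)-BINOL would be used.

Step 1
Reactants: 1 3,4-bis(benzyloxy)benzaldehyde; 2 (E)-1-methoxy-3-(trimethylsilyloxy)buta-1,3-diene (Danishefsky's diene)
Product: 4 (S)-2-[3,4-bis(benzyloxy)phenyl]-2,3-dihydro-4H-pyran-4-one, via silyl aldol adduct 3 (not isolated)
Conditions: (S)-BINOL (20 mol %), Ti(OiPr)4 (10 mol %), 4 Å MS, toluene, 0 °C; then TFA (cat.), CH2Cl2, 0 °C, brief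
Reagents that add atoms: none
Why: The catalytic asymmetric hetero-Diels–Alder reaction of this diene with aromatic aldehydes (Mukaiyama aldol then cyclisation pathway) is well established; the (S)-ligand should direct C2–C3 bond formation to the Si face and so set C2, and brief acid closes ring C by oxa-Michael addition with loss of methanol.

Step 2
Reactants: 4 (S)-2-[3,4-bis(benzyloxy)phenyl]-2,3-dihydro-4H-pyran-4-one
Product: 5 (2R,3R)-2-[3,4-bis(benzyloxy)phenyl]-4-oxo-3,4-dihydro-2H-pyran-3-yl acetate
Conditions: Mn(OAc)3 (3 equiv), benzene, reflux, Dean–Stark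
Reagents that add atoms: manganese triacetate, CC(=O)[O-].CC(=O)[O-].CC(=O)[O-].[Mn+3]
Why: The Mn(OAc)3 α'-acetoxylation of enones is known on 2-substituted 2,3-dihydropyran-4-ones; acetate is delivered to the C3 enolate/radical on the face opposite the pseudo-equatorial C2 aryl group, which gives the trans diequatorial product that is also the more stable epimer.

Step 3
Reactants: 5 (2R,3R)-2-[3,4-bis(benzyloxy)phenyl]-4-oxo-3,4-dihydro-2H-pyran-3-yl acetate
Product: 7 (2R,3R)-2-[3,4-bis(benzyloxy)phenyl]-4-oxo-5-(phenylsulfanyl)-3,4-dihydro-2H-pyran-3-yl acetate, via chloro sulfide adduct 6 (not isolated)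
Conditions: PhSCl (1.1 equiv, freshly distilled), CH2Cl2, −78 to 0 °C; then 2,6-lutidine, 0 °C
Reagents that add atoms: benzenesulfenyl chloride, ClSc1ccccc1
Why: This is electrophilic sulfenylation by sulfenyl chloride addition and dehydrochlorination, as used on cyclic enol ethers, flavones and enaminones; sulfur goes to C5, the nucleophilic carbon of the O1–C6=C5 enol ether, and the acidified C5–H of 6 is lost to a base too weak to touch C3 or open the ring.

Step 4
Reactants: 7 (2R,3R)-2-[3,4-bis(benzyloxy)phenyl]-4-oxo-5-(phenylsulfanyl)-3,4-dihydro-2H-pyran-3-yl acetate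
Product: 8 (2R,3R)-2-[3,4-bis(benzyloxy)phenyl]-4-oxo-5-(phenylsulfinyl)-3,4-dihydro-2H-pyran-3-yl acetate (both epimers at sulfur, used together)
Conditions: mCPBA (1.0 equiv), NaHCO3, CH2Cl2, −78 to −20 °C
Reagents that add atoms: 3-chloroperoxybenzoic acid (mCPBA), O=C(OO)c1cccc(Cl)c1
Why: In this sulfide-to-sulfoxide oxidation with one equivalent of peracid at low temperature, sulfur is far more nucleophilic than the electron-poor enone alkene or the benzyl ethers, and the sulfur configuration is irrelevant because the group is expelled later.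

Step 5
Reactants: 9 methyl (E)-3-methoxybut-2-enoate
Product: 11 (1E)-1,3-dimethoxy-1-(trimethylsilyloxy)buta-1,3-diene (Brassard's diene), via lithium dienolate 10 (not isolated)
Conditions: LiN(iPr)2, THF, −78 °C; then Me3SiCl, −78 °C to rt; distillation
Reagents that add atoms: chlorotrimethylsilane, C[Si](C)(C)Cl
Why: γ-Deprotonation of the β-methoxy crotonate followed by O-silylation of the extended enolate is the standard preparation of this vinylogous silyl ketene acetal, and its C1=C2 geometry is of no consequence because C1 ends up as an aromatic carbon.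

Step 6
Reactants: 8 (2R,3R)-2-[3,4-bis(benzyloxy)phenyl]-4-oxo-5-(phenylsulfinyl)-3,4-dihydro-2H-pyran-3-yl acetate; 11 (1E)-1,3-dimethoxy-1-(trimethylsilyloxy)buta-1,3-diene
Product: 14 3-O-acetylpadmatin 3',4'-dibenzyl ether, via cycloadduct 12 (not isolated), via aryl silyl ether 13 (not isolated)
Conditions: 11 (3 equiv), toluene, rt to 80 °C; then THF–0.1 M aq HCl, rt
Reagents that add atoms: none
Why: Proposed new method: the unsubstituted CH2 terminus of 11, its most nucleophilic carbon, attacks pyranone C6 of 8 (β-carbon of the sulfinyl enone, future C8a) while the acetal carbon bonds to C5 (future C4a) to give cis-fused 12, in which the sulfinyl group at C4a and the hydrogen at C8a are cis, so benzenesulfenic acid leaves by thermal syn elimination, methanol follows by 1,4-elimination across C5 and C8, and dilute acid cleaves silyl ether 13 to the chelated 5-OH of 14. The closest known reaction types are the benzannulation of 2-haloquinones with 1,3-dioxygenated silyloxy dienes and the cycloaddition–elimination of 3-sulfinylchromones with such dienes, whereas a monocyclic 5-sulfinyl-2,3-dihydropyran-4-one has not served as the two-carbon partner. Ring A closes as a six-membered carbocycle by an intermolecular normal-electron-demand [4+2] cycloaddition that forms C8–C8a and C4a–C5, and a stepwise variant (Mukaiyama–Michael addition, then 6-exo-trig attack of the α-sulfinyl enolate on the ester-derived carbon) would form the same two bonds. No stereocentre of 14 is made here, since C4a, C5, C8a and sulfur are flattened or expelled, so facial and endo/exo selectivity are irrelevant and C2 and C3 remain spectators in a medium that stays neutral until the short acid wash. The one selectivity required is regiochemical (5-OH/7-OMe, not the 8-oxygenated 6-methoxy isomer), and it is secured by pairing the donor terminus of the diene with the only electrophilic alkene carbon of 8. The sulfoxide lowers the LUMO of an alkene otherwise deactivated by O1, and its only β-hydrogen sits at C8a, so elimination can run in one direction only.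

Step 7
Reactants: 14 3-O-acetylpadmatin 3',4'-dibenzyl ether
Product: 15 3-O-acetylpadmatin
Conditions: H2 (1 atm), 10% Pd/C, EtOAc, rt (14 chromatographed free of sulfur residues beforehand)
Reagents that add atoms: none
Why: Hydrogenolysis of aryl benzyl ethers over Pd/C under neutral conditions is routine for dihydroflavonols; it should leave the acetate, the chelated aryl ketone, the C2–O1 bond and the base-labile C2 and C3 centres intact.

**Compound list**
1 | 3,4-bis(benzyloxy)benzaldehyde | O=Cc1ccc(OCc2ccccc2)c(OCc2ccccc2)c1 | starting material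
2 | (E)-1-methoxy-3-(trimethylsilyloxy)buta-1,3-diene | CO/C=C/C(=C)O[Si](C)(C)C | starting material
3 | (S,E)-5-[3,4-bis(benzyloxy)phenyl]-1-methoxy-5-(trimethylsilyloxy)pent-1-en-3-one | CO/C=C/C(=O)C[C@H](O[Si](C)(C)C)c1ccc(OCc2ccccc2)c(OCc2ccccc2)c1 | intermediate
4 | (S)-2-[3,4-bis(benzyloxy)phenyl]-2,3-dihydro-4H-pyran-4-one | O1[C@H](c2ccc(OCc3ccccc3)c(OCc3ccccc3)c2)CC(=O)C=C1 | intermediate
5 | (2R,3R)-2-[3,4-bis(benzyloxy)phenyl]-4-oxo-3,4-dihydro-2H-pyran-3-yl acetate | O1[C@H](c2ccc(OCc3ccccc3)c(OCc3ccccc3)c2)[C@@H](OC(C)=O)C(=O)C=C1 | intermediate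
6 | (2R,3R)-2-[3,4-bis(benzyloxy)phenyl]-6-chloro-4-oxo-5-(phenylsulfanyl)tetrahydro-2H-pyran-3-yl acetate (trans addition at C5/C6, configuration there not defined) | O1[C@H](c2ccc(OCc3ccccc3)c(OCc3ccccc3)c2)[C@@H](OC(C)=O)C(=O)C(Sc2ccccc2)C1Cl | intermediate
7 | (2R,3R)-2-[3,4-bis(benzyloxy)phenyl]-4-oxo-5-(phenylsulfanyl)-3,4-dihydro-2H-pyran-3-yl acetate | O1[C@H](c2ccc(OCc3ccccc3)c(OCc3ccccc3)c2)[C@@H](OC(C)=O)C(=O)C(Sc2ccccc2)=C1 | intermediate
8 | (2R,3R)-2-[3,4-bis(benzyloxy)phenyl]-4-oxo-5-(phenylsulfinyl)-3,4-dihydro-2H-pyran-3-yl acetate (both epimers at sulfur) | O1[C@H](c2ccc(OCc3ccccc3)c(OCc3ccccc3)c2)[C@@H](OC(C)=O)C(=O)C(S(=O)c2ccccc2)=C1 | intermediate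
9 | methyl (E)-3-methoxybut-2-enoate | CO/C(C)=C/C(=O)OC | starting material
10 | lithium (1Z)-1,3-dimethoxybuta-1,3-dien-1-olate | C=C(OC)/C=C(\OC)[O-].[Li+] | intermediate
11 | (1E)-1,3-dimethoxy-1-(trimethylsilyloxy)buta-1,3-diene | C=C(OC)/C=C(\OC)O[Si](C)(C)C | intermediate
12 | (2R,3R)-2-[3,4-bis(benzyloxy)phenyl]-5,7-dimethoxy-4-oxo-4a-(phenylsulfinyl)-5-(trimethylsilyloxy)-3,4,4a,5,8,8a-hexahydro-2H-chromen-3-yl acetate (sulfinyl at C4a cis to H at C8a; drawn for diene attack on the face opposite the C2 aryl group; C5 and sulfur not defined; all isomers converge on 14) | COC1=CC(OC)(O[Si](C)(C)C)[C@@]2(S(=O)c3ccccc3)[C@@H](C1)O[C@H](c1ccc(OCc3ccccc3)c(OCc3ccccc3)c1)[C@@H](OC(C)=O)C2=O | intermediate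
13 | (2R,3R)-2-[3,4-bis(benzyloxy)phenyl]-7-methoxy-4-oxo-5-(trimethylsilyloxy)chroman-3-yl acetate | COc1cc(O[Si](C)(C)C)c2c(c1)O[C@H](c1ccc(OCc3ccccc3)c(OCc3ccccc3)c1)[C@@H](OC(C)=O)C2=O | intermediate
14 | (2R,3R)-2-[3,4-bis(benzyloxy)phenyl]-5-hydroxy-7-methoxy-4-oxochroman-3-yl acetate (3-O-acetylpadmatin 3',4'-dibenzyl ether) | COc1cc(O)c2c(c1)O[C@H](c1ccc(OCc3ccccc3)c(OCc3ccccc3)c1)[C@@H](OC(C)=O)C2=O | intermediate
15 | (2R,3R)-2-(3,4-dihydroxyphenyl)-5-hydroxy-7-methoxy-4-oxochroman-3-yl acetate (3-O-acetylpadmatin) | COc1cc(O)c2c(c1)O[C@H](c1ccc(O)c(O)c1)[C@@H](OC(C)=O)C2=O | target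

**Total steps:** 7. **Longest linear sequence:** 6 (steps 1, 2, 3, 4, 6, 7).

**Steps most likely to fail**

**Step 6.**
- What may go wrong:
  - Donation from O1 may make the cycloaddition too slow.
  - Silyl transfer from the ketene acetal to the sulfoxide oxygen may start a Pummerer-type diversion.
  - An inverse-demand hetero-cycloaddition across O=C4–C5=C6 may compete.
  - A stepwise Michael adduct may open ring C by β-elimination of O1.
- Fallback: known flavonoid chemistry that builds ring C onto a preformed ring A. It sets out from 1 and returns at 14.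
  - Commercial 2',6'-dihydroxy-4'-methoxyacetophenone is protected (MOMCl, NaH, DMF) as 1-[4-methoxy-2,6-bis(methoxymethoxy)phenyl]ethanone F1.
  - Claisen–Schmidt condensation of this ketone with 1 (KOH, EtOH) should give (E)-3-[3,4-bis(benzyloxy)phenyl]-1-[4-methoxy-2,6-bis(methoxymethoxy)phenyl]prop-2-en-1-one F2.
  - Juliá–Colonna epoxidation (poly-L-leucine, urea–H2O2, DBU, THF) should give the trans-(2R,3S)-epoxy ketone F3.
  - HCl in MeOH removes both MOM groups, so a freed phenol opens the epoxide at the benzylic carbon with inversion to give (2R,3R)-padmatin 3',4'-dibenzyl ether F4.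
  - Acetylation of the secondary 3-OH (Ac2O, 1 equiv, pyridine, 0 °C), which the chelated 5-OH should not contest, leads back to 14.

**Step 3.**
- What may go wrong:
  - Attack of the sulfenyl chloride on the push–pull alkene may be slow enough for sulfenylation of the dialkoxyarene to compete.
  - The ring may open during dehydrochlorination.
- Fallback: halogenation then cross-coupling. It sets out from 5 and returns at 7.
  - α-Iodination of the enone with iodine and pyridine in CH2Cl2 should give (2R,3R)-2-[3,4-bis(benzyloxy)phenyl]-5-iodo-4-oxo-3,4-dihydro-2H-pyran-3-yl acetate F5.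
  - A base-free Migita-type C–S coupling (Bu3SnSPh, Pd(PPh3)4, toluene, 90 °C) then exchanges iodine for the phenylsulfanyl group to give 7.

**Step 2.**
- What may go wrong:
  - Conversion may be incomplete.
  - Trans selectivity may erode.
  - The benzyl ethers or the electron-rich ring may be attacked oxidatively in the hot manganese medium.
- Fallback: enol silane oxidation. It sets out from 4 and returns at 5.
  - Soft enolisation (Me3SiOTf, Et3N, CH2Cl2, 0 °C) should give (S)-2-[3,4-bis(benzyloxy)phenyl]-4-(trimethylsilyloxy)-2H-pyran F6.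
  - Rubottom oxidation with dimethyldioxirane (acetone, −40 °C), on the C3=C4 face opposite the aryl group, and mild hydrolysis should give (2R,3R)-2-[3,4-bis(benzyloxy)phenyl]-3-hydroxy-2,3-dihydro-4H-pyran-4-one F7.
  - Ac2O in pyridine converts this alcohol into 5.

**Further compounds**
F1 | step 6 | 1-[4-methoxy-2,6-bis(methoxymethoxy)phenyl]ethanone | CC(=O)c1c(OCOC)cc(OC)cc1OCOC
F2 | step 6 | (E)-3-[3,4-bis(benzyloxy)phenyl]-1-[4-methoxy-2,6-bis(methoxymethoxy)phenyl]prop-2-en-1-one | COCOc1cc(OC)cc(OCOC)c1C(=O)/C=C/c1ccc(OCc2ccccc2)c(OCc2ccccc2)c1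
F3 | step 6 | [(2R,3S)-3-[3,4-bis(benzyloxy)phenyl]oxiran-2-yl][4-methoxy-2,6-bis(methoxymethoxy)phenyl]methanone | COCOc1cc(OC)cc(OCOC)c1C(=O)[C@@H]1O[C@H]1c1ccc(OCc2ccccc2)c(OCc2ccccc2)c1
F4 | step 6 | (2R,3R)-2-[3,4-bis(benzyloxy)phenyl]-3,5-dihydroxy-7-methoxychroman-4-one (padmatin 3',4'-dibenzyl ether) | COc1cc(O)c2c(c1)O[C@H](c1ccc(OCc3ccccc3)c(OCc3ccccc3)c1)[C@@H](O)C2=O
F5 | step 3 | (2R,3R)-2-[3,4-bis(benzyloxy)phenyl]-5-iodo-4-oxo-3,4-dihydro-2H-pyran-3-yl acetate | O1[C@H](c2ccc(OCc3ccccc3)c(OCc3ccccc3)c2)[C@@H](OC(C)=O)C(=O)C(I)=C1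
F6 | step 2 | (S)-2-[3,4-bis(benzyloxy)phenyl]-4-(trimethylsilyloxy)-2H-pyran | O1[C@H](c2ccc(OCc3ccccc3)c(OCc3ccccc3)c2)C=C(O[Si](C)(C)C)C=C1
F7 | step 2 | (2R,3R)-2-[3,4-bis(benzyloxy)phenyl]-3-hydroxy-2,3-dihydro-4H-pyran-4-one | O1[C@H](c2ccc(OCc3ccccc3)c(OCc3ccccc3)c2)[C@@H](O)C(=O)C=C1
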